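the same everywhere: substrate 0.050 M
- eta: partner 0.25 M; free catalyst 0.75 mM; run made earlier
- epsilon: partner 0.25 M; free catalyst 1.6 mM; run made earlier
- beta: partner 0.25 M; free catalyst 2.4 mM; run made earlier
- delta: partner 0.33 M; free catalyst 2.8 mM; run made earlier
- alder: partner 0.250 M; free catalyst 2.8 mM; time 20 min
- cedar: partner 0.500 M; free catalyst 0.80 mM; time 20 min

| run | time / min | target / % |
|---|---|---|
| eta | 2.00 | 0 |
| eta | 4.00 | 5 |
| eta | 6.00 | 7 |
| eta | 8.00 | 7 |
| eta | 10.0 | 8 |
| epsilon | 2.00 | 1 |
| epsilon | 4.00 | 4 |
| epsilon | 6.00 | 10 |
| epsilon | 8.00 | 15 |
| epsilon | 10.0 | 16 |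
| beta | 0.833 | 1 |
| beta | 2.50 | 3 |
| beta | 5.00 | 13 |
| beta | 8.00 | 19 |
| beta | 10.0 | 25 |
| delta | 2.00 | 6 |
| delta | 4.00 | 12 |
| delta | 6.00 | 19 |
| delta | 8.00 | 27 |
| delta | 10.0 | 30 |

(scatter of a reading: 1.5 percentage points)



* which of the two ends with the higher amount of target, in percent of the substrate charged ("neither" if they lie within 2 percentage points) (alder / cedar / neither)
* target at the end, in percent of the substrate charged, alder
* target at the end, in percent of the substrate charged, cedar

1. The constants are hidden, so I read one from a run. I take beta, whose last reading of 25% at 10.0 min is higher than those of eta and epsilon.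

2. Partner is charged in larger amount than substrate, at 5.00 equivalents in alder. So I treat substrate as pseudo-first-order, with [free catalyst] as a factor. Minus the logarithm of the fraction left then grows with [free catalyst] times time. Beta's reading gives 0.288.

3. I scale that value by [free catalyst] times time, relative to beta, and call the result the exposure number. It counts how many e-foldings of substrate a flask receives. Target is one minus the exponential of minus that number.

4. I test it at the last reading of each other run. It gives 8.60% for eta, 17.5% for epsilon and 28.5% for delta. The readings are 8%, 16% and 30%, so the gaps stay near the scatter of 1.5 percentage points. One number carries these runs. But delta's [partner] of 0.33 M shows no clear effect, and cedar's 0.500 M lies beyond these runs, so cedar's figure is my weaker one.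

5. Alder's exposure number, beta's value scaled to its catalyst and time, is 0.671, which gives 48.9%. Cedar's is 0.192, which gives 17.5%. I expect alder to end higher.

6. The forecast says alder, with 38% for alder and 14% for cedar, and reads in the runs a hint that “the catalyst dies after a limited number of turnovers”.

7. The flask gives alder, with 52.6% for alder and 21.6% for cedar.

    substrate + catalyst intermediate A ⇌ idle complex, settled at all times (K = 7.80 M⁻¹)
    catalyst intermediate B ⇌ released group + catalyst intermediate C (K = 0.233 M, k = 268 min⁻¹)
    partner + catalyst intermediate A ⇌ catalyst intermediate B (K = 3.70 M⁻¹, k = 9.14 M⁻¹ min⁻¹)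
    catalyst intermediate C → catalyst intermediate D (k = 5.25 min⁻¹)
    substrate + free catalyst ⇌ catalyst intermediate A (K = 57.5 M⁻¹, k = 42.2 M⁻¹ min⁻¹)
    catalyst intermediate D → free catalyst + target (k = 3.14 min⁻¹)

8. Alder's exposure number is 3.49 times cedar's, the ratio of their [free catalyst]. Cedar trails alder because of its smaller [free catalyst]: with alder's catalyst, cedar reaches 63.5% instead of 21.6%. Its larger [partner] is a part of the story that pulls the other way.

9. A neighbour flask is alder with 0.700 mM of free catalyst. Its exposure number is 0.168, which gives 15.4%, and the computed flask gives 15.0%.

(The numbers in the tables are simulated for substances that don't exist, noise included.)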